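**Retrosynthetic overview**

1. The esters are installed last (C6 tiglate, then C4 angelate, then release of C7–OH). The C6 oxygen comes from hydroxylation of the C1/C6 enolate of a 4-silyloxy-5-isopropylcyclohexenone, anti to the C5 isopropyl group.
2. The route rests on one feature of the six-membered ring: the C1 carbonyl and the C4 oxygen sit 1,4 across the C2=C3 alkene. That pattern is what is left when a 2-silyloxyfuran (C1–C4 plus its ring oxygen) takes up an alkene as C5–C6 and the 1,4-oxygen bridge opens.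
3. Key disconnection: C4–C5 and C6–C1, leading to 3-(TBDPS-oxymethyl)-2-(trimethylsilyloxy)furan and the (E)-4-methylpent-2-enoyl oxazolidinone under Cu(OTf)2/bis(oxazoline). The imide carbon on C6 is only an activating group and is removed afterwards by alcoholysis and decarboxylation.
4. The furan comes from 3-furanmethanol (alkoxide-directed C2 lithiation, borylation/oxidation, two silylations); the imide comes from the acid and oxazolidin-2-one.
5. The carbocycle is the only ring and is formed in the key step.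

Key step: step 5

Numbering used below: C1 ketone, C2 (bearing C7, the exocyclic CH2O), C3, C4 (O), C5 (isopropyl), C6 (O).

Assumption: the sense of induction is taken from the square-planar chelate model, in which the tert-butyl group of a (4S)-oxazoline covers the alpha-Si face of the bound s-cis enoyl imide. The target needs attack on the alpha-Si/beta-Re face, hence the (R,R)-ligand; if the sense proved opposite, the (S,S)-ligand would be used with no other change.

**Route**

Step 1
Reactants: 1 3-furanmethanol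
Product: 4 3-(hydroxymethyl)furan-2(5H)-one, via 2-lithio-3-(lithiooxymethyl)furan 2 (not isolated), via dilithium furyltrimethoxyborate 3 (not isolated)
Conditions: n-BuLi (2.2 equiv), DME, 0 °C; B(OMe)3, −78 °C → rt; AcOH then 30% H2O2, 0 °C → rt
Reagents that add atoms: hydrogen peroxide, OO
Why: Alkoxide-directed ortho-lithiation puts lithium on furan C2 (silyl ethers of this alcohol lithiate at C5 or suffer O-to-C silyl shift, so the free alcohol is used and silicon is added afterwards), and borylation followed by oxidative C–B cleavage delivers the C2-oxygenated furan as its conjugated lactone tautomer.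

Step 2
Reactants: 4 3-(hydroxymethyl)furan-2(5H)-one
Product: 5 3-{[(tert-butyldiphenylsilyl)oxy]methyl}furan-2(5H)-one
Conditions: TBDPSCl, imidazole, DMF, 0 °C → rt
Reagents that add atoms: tert-butyldiphenylsilyl chloride, CC(C)(C)[Si](Cl)(c1ccccc1)c1ccccc1
Why: Standard imidazole-promoted O-silylation of a primary alcohol.

Step 3
Reactants: 5 3-{[(tert-butyldiphenylsilyl)oxy]methyl}furan-2(5H)-one
Product: 6 3-{[(tert-butyldiphenylsilyl)oxy]methyl}-2-(trimethylsilyloxy)furan
Conditions: TMSOTf, Et3N, CH2Cl2, 0 °C; pentane trituration, used crude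
Reagents that add atoms: trimethylsilyl triflate, C[Si](C)(C)OS(=O)(=O)C(F)(F)F
Why: Soft enolisation of the butenolide (gamma-deprotonation) with O-silylation gives the aromatic 2-silyloxyfuran, the usual preparation of silyl dienolates of this type.

Step 4
Reactants: 7 (E)-4-methylpent-2-enoic acid; 8 oxazolidin-2-one
Product: 10 3-[(E)-4-methylpent-2-enoyl]oxazolidin-2-one, via mixed pivalic anhydride 9 (not isolated)
Conditions: PivCl, Et3N, THF, −20 °C; then LiCl, oxazolidin-2-one, rt
Reagents that add atoms: none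
Why: Mixed-anhydride N-acylation of the oxazolidinone assisted by LiCl, with attack at the less hindered enoyl carbonyl and no change of the (E)-alkene.

Step 5
Reactants: 6 3-{[(tert-butyldiphenylsilyl)oxy]methyl}-2-(trimethylsilyloxy)furan; 10 3-[(E)-4-methylpent-2-enoyl]oxazolidin-2-one
Product: 12 (4R,5R,6R)-2-{[(tert-butyldiphenylsilyl)oxy]methyl}-4-hydroxy-6-(2-oxooxazolidine-3-carbonyl)-5-(propan-2-yl)cyclohex-2-en-1-one, via oxa-bridged cycloadduct 11 (not isolated)
Conditions: Cu(OTf)2 (10 mol%), 2,2'-(propane-2,2-diyl)bis[(4R)-4-tert-butyl-4,5-dihydro-1,3-oxazole] (11 mol%), 4 Å MS, CH2Cl2, −78 → −20 °C, no alcohol additive; then aq citric acid, THF, 0 °C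
Reagents that add atoms: none
Why: Proposed new method: the Cu(OTf)2/bis(oxazoline) complex binds the imide as a square-planar two-point chelate in its s-cis form, furan C5 attacks the beta carbon (C4–C5) and, since no proton source is present, the copper-bound enolate carbon closes C6–C1 onto the silyloxy-substituted oxocarbenium carbon, concertedly or in two stages, to give bridged ketal 11, whose C1–O bridge bond then ionises under the Lewis acid with help from the silyloxy lone pair to leave the C1 ketone and the C4 oxygen, freed as the alcohol on citric acid work-up. The closest known reactions are the Cu(OTf)2/bis(oxazoline)-catalysed vinylogous Mukaiyama–Michael addition of 2-silyloxyfurans to N-enoyl oxazolidinones, which normally stops at the butenolide, and the thermal Diels–Alder/bridge-opening of 2-silyloxyfurans to 4-hydroxycyclohexenones. The carbocycle is closed as a formal endo [4+2] across furan C2 and C5, the second bond corresponding to a 6-exo-trig attack of the enolate carbon on the activated lactone-type carbon. C5 and C6 follow from suprafacial addition to the (E)-alkene on the face left open by the ligand tert-butyl group (the alpha-Si/beta-Re face with the (R,R)-ligand), C4 is set relative to C5 by the endo approach of the imide, which puts isopropyl exo and hence cis to the oxygen bridge (the relation normally favoured in such additions), and C6, trans to isopropyl, is also the thermodynamic epimer of the beta-keto imide. The step needs C5-to-beta-carbon regiochemistry, which the vinylogous polarity of the silyl dienolate and the remote C3 substituent secure, endo topology, and ring closure that outruns silyl transfer to the enolate, which the absence of alcohol additives and the bulky, weakly basic TBDPS ether (no ionisation of the furfuryl-type C7–O bond) are meant to favour.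

Step 6
Reactants: 12 (4R,5R,6R)-2-{[(tert-butyldiphenylsilyl)oxy]methyl}-4-hydroxy-6-(2-oxooxazolidine-3-carbonyl)-5-(propan-2-yl)cyclohex-2-en-1-one
Product: 13 (4R,5R,6R)-4-[(tert-butyldimethylsilyl)oxy]-2-{[(tert-butyldiphenylsilyl)oxy]methyl}-6-(2-oxooxazolidine-3-carbonyl)-5-(propan-2-yl)cyclohex-2-en-1-one
Conditions: TBSOTf (1.15 equiv), 2,6-lutidine, CH2Cl2, −78 °C
Reagents that add atoms: tert-butyldimethylsilyl triflate, CC(C)(C)[Si](C)(C)OS(=O)(=O)C(F)(F)F
Why: Silyl triflate O-silylation of the hindered C4 alcohol is fast at −78 °C and caps it before C6 can epimerise and the hydroxyl attack the imide, and the weak base leaves the stereocentres untouched.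

Step 7
Reactants: 13 (4R,5R,6R)-4-[(tert-butyldimethylsilyl)oxy]-2-{[(tert-butyldiphenylsilyl)oxy]methyl}-6-(2-oxooxazolidine-3-carbonyl)-5-(propan-2-yl)cyclohex-2-en-1-one
Product: 14 prop-2-en-1-yl (1R,5R,6R)-5-[(tert-butyldimethylsilyl)oxy]-3-{[(tert-butyldiphenylsilyl)oxy]methyl}-2-oxo-6-(propan-2-yl)cyclohex-3-ene-1-carboxylate
Conditions: allyl alcohol, Sm(OTf)3 (10 mol%), CH2Cl2, rt
Reagents that add atoms: allyl alcohol, C=CCO
Why: Lewis-acid-catalysed alcoholysis (transesterification) of an N-acyl oxazolidinone, in which chelation of the imide carbonyls activates the exocyclic acyl carbon under non-basic conditions; any epimerisation at C6 is irrelevant because that centre becomes CH2 in the next step.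

Step 8
Reactants: 14 prop-2-en-1-yl (1R,5R,6R)-5-[(tert-butyldimethylsilyl)oxy]-3-{[(tert-butyldiphenylsilyl)oxy]methyl}-2-oxo-6-(propan-2-yl)cyclohex-3-ene-1-carboxylate
Product: 16 (4R,5S)-4-[(tert-butyldimethylsilyl)oxy]-2-{[(tert-butyldiphenylsilyl)oxy]methyl}-5-(propan-2-yl)cyclohex-2-en-1-one, via beta-keto acid 15 (not isolated)
Conditions: Pd(OAc)2 (5 mol%), PPh3 (10 mol%), HCO2H, Et3N, THF, rt
Reagents that add atoms: none
Why: Tsuji deallylation–decarboxylation: zerovalent palladium formed in situ ionises the allyl ester, formate reduces the pi-allyl unit to propene, and the beta-keto acid loses CO2 at room temperature without touching the enone or the silyl ethers.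

Step 9
Reactants: 16 (4R,5S)-4-[(tert-butyldimethylsilyl)oxy]-2-{[(tert-butyldiphenylsilyl)oxy]methyl}-5-(propan-2-yl)cyclohex-2-en-1-one
Product: 18 (4S,5R,6R)-4-[(tert-butyldimethylsilyl)oxy]-2-{[(tert-butyldiphenylsilyl)oxy]methyl}-6-hydroxy-5-(propan-2-yl)cyclohex-2-en-1-one, via sodium dienolate 17 (not isolated)
Conditions: NaN(SiMe3)2 (1.1 equiv), THF, −78 °C; 2-(phenylsulfonyl)-3-phenyloxaziridine, −78 °C; AcOH quench
Reagents that add atoms: 2-(phenylsulfonyl)-3-phenyloxaziridine, O=S(=O)(c1ccccc1)N1OC1c1ccccc1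
Why: Kinetic alpha'-deprotonation gives the cross-conjugated enolate, and enolate hydroxylation with the N-sulfonyloxaziridine delivers oxygen to C6 on the face opposite the adjacent C5 isopropyl group (and the cis C4 silyloxy group), setting C6 trans to isopropyl, which is also the more stable epimer.

Step 10
Reactants: 18 (4S,5R,6R)-4-[(tert-butyldimethylsilyl)oxy]-2-{[(tert-butyldiphenylsilyl)oxy]methyl}-6-hydroxy-5-(propan-2-yl)cyclohex-2-en-1-one
Product: 19 (4S,5R,6R)-4-[(tert-butyldimethylsilyl)oxy]-2-{[(tert-butyldiphenylsilyl)oxy]methyl}-6-[(E)-2-methylbut-2-enoyloxy]-5-(propan-2-yl)cyclohex-2-en-1-one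
Conditions: tigloyl chloride, pyridine, DMAP (cat.), CH2Cl2, 0 °C → rt
Reagents that add atoms: (E)-2-methylbut-2-enoyl chloride, C/C=C(\C)C(=O)Cl
Why: DMAP-catalysed acylation of the secondary alpha-ketol with an acid chloride whose (E)-alkene is the stable geometry, so no isomerisation is at stake.

Step 11
Reactants: 19 (4S,5R,6R)-4-[(tert-butyldimethylsilyl)oxy]-2-{[(tert-butyldiphenylsilyl)oxy]methyl}-6-[(E)-2-methylbut-2-enoyloxy]-5-(propan-2-yl)cyclohex-2-en-1-one
Product: 20 (4S,5S,6R)-2-{[(tert-butyldiphenylsilyl)oxy]methyl}-4-hydroxy-6-[(E)-2-methylbut-2-enoyloxy]-5-(propan-2-yl)cyclohex-2-en-1-one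
Conditions: HF·pyridine, pyridine, THF, 0 °C → rt
Reagents that add atoms: none
Why: Selective desilylation, since under buffered acidic fluoride a TBS ether is cleaved much faster than a TBDPS ether, and the mildly acidic medium avoids base-induced epimerisation at C6.

Step 12
Reactants: 20 (4S,5S,6R)-2-{[(tert-butyldiphenylsilyl)oxy]methyl}-4-hydroxy-6-[(E)-2-methylbut-2-enoyloxy]-5-(propan-2-yl)cyclohex-2-en-1-one
Product: 21 (4S,5S,6R)-2-{[(tert-butyldiphenylsilyl)oxy]methyl}-4-[(Z)-2-methylbut-2-enoyloxy]-6-[(E)-2-methylbut-2-enoyloxy]-5-(propan-2-yl)cyclohex-2-en-1-one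
Conditions: angelic acid, 2,4,6-trichlorobenzoyl chloride, Et3N, toluene, rt; then 20, 75 °C, no DMAP
Reagents that add atoms: (Z)-2-methylbut-2-enoic acid, C/C=C(/C)C(=O)O
Why: Yamaguchi esterification through the mixed trichlorobenzoic anhydride without a nucleophilic catalyst, the protocol under which the (Z)-alkene of angelic acid is expected to persist while the hindered C4 alcohol is acylated with retention at C4.

Step 13
Reactants: 21 (4S,5S,6R)-2-{[(tert-butyldiphenylsilyl)oxy]methyl}-4-[(Z)-2-methylbut-2-enoyloxy]-6-[(E)-2-methylbut-2-enoyloxy]-5-(propan-2-yl)cyclohex-2-en-1-one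
Product: 22 (4S,5S,6R)-2-(hydroxymethyl)-4-[(Z)-2-methylbut-2-enoyloxy]-6-[(E)-2-methylbut-2-enoyloxy]-5-(propan-2-yl)cyclohex-2-en-1-one
Conditions: HF·pyridine, THF, rt
Reagents that add atoms: none
Why: Fluoride-mediated cleavage of the TBDPS ether under acidic conditions, which spare both esters, the (Z)-alkene and the epimerisable C6 centre; the freed C7 hydroxyl has no ester within reach for acyl migration.

**Compound list**

1 | 3-furanmethanol | OCc1ccoc1 | starting material
2 | 2-lithio-3-(lithiooxymethyl)furan | [Li]OCc1ccoc1[Li] | intermediate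
3 | dilithium trimethoxy[3-(oxidomethyl)furan-2-yl]borate | [Li+].[Li+].[O-]Cc1ccoc1[B-](OC)(OC)OC | intermediate
4 | 3-(hydroxymethyl)furan-2(5H)-one | O=C1OCC=C1CO | intermediate
5 | 3-{[(tert-butyldiphenylsilyl)oxy]methyl}furan-2(5H)-one | O=C1OCC=C1CO[Si](c1ccccc1)(c1ccccc1)C(C)(C)C | intermediate
6 | 3-{[(tert-butyldiphenylsilyl)oxy]methyl}-2-(trimethylsilyloxy)furan | C[Si](C)(C)Oc1occc1CO[Si](c1ccccc1)(c1ccccc1)C(C)(C)C | intermediate
7 | (E)-4-methylpent-2-enoic acid | CC(C)/C=C/C(=O)O | starting material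
8 | oxazolidin-2-one | O=C1NCCO1 | starting material
9 | (E)-4-methylpent-2-enoic pivalic anhydride | CC(C)/C=C/C(=O)OC(=O)C(C)(C)C | intermediate
10 | 3-[(E)-4-methylpent-2-enoyl]oxazolidin-2-one | CC(C)/C=C/C(=O)N1CCOC1=O | intermediate
11 | 3-{[(1R,2R,3R,4R)-6-{[(tert-butyldiphenylsilyl)oxy]methyl}-3-(propan-2-yl)-1-(trimethylsilyloxy)-7-oxabicyclo[2.2.1]hept-5-en-2-yl]carbonyl}oxazolidin-2-one (acyl endo, isopropyl exo) | O2[C@H]1C=C(CO[Si](c3ccccc3)(c3ccccc3)C(C)(C)C)[C@]2(O[Si](C)(C)C)[C@H](C(=O)N3CCOC3=O)[C@H]1C(C)C | intermediate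
12 | (4R,5R,6R)-2-{[(tert-butyldiphenylsilyl)oxy]methyl}-4-hydroxy-6-(2-oxooxazolidine-3-carbonyl)-5-(propan-2-yl)cyclohex-2-en-1-one | O[C@H]1C=C(CO[Si](c2ccccc2)(c2ccccc2)C(C)(C)C)C(=O)[C@H](C(=O)N2CCOC2=O)[C@H]1C(C)C | intermediate
13 | (4R,5R,6R)-4-[(tert-butyldimethylsilyl)oxy]-2-{[(tert-butyldiphenylsilyl)oxy]methyl}-6-(2-oxooxazolidine-3-carbonyl)-5-(propan-2-yl)cyclohex-2-en-1-one | CC(C)(C)[Si](C)(C)O[C@H]1C=C(CO[Si](c2ccccc2)(c2ccccc2)C(C)(C)C)C(=O)[C@H](C(=O)N2CCOC2=O)[C@H]1C(C)C | intermediate
14 | prop-2-en-1-yl (1R,5R,6R)-5-[(tert-butyldimethylsilyl)oxy]-3-{[(tert-butyldiphenylsilyl)oxy]methyl}-2-oxo-6-(propan-2-yl)cyclohex-3-ene-1-carboxylate | CC(C)(C)[Si](C)(C)O[C@H]1C=C(CO[Si](c2ccccc2)(c2ccccc2)C(C)(C)C)C(=O)[C@H](C(=O)OCC=C)[C@H]1C(C)C | intermediate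
15 | (1R,5R,6R)-5-[(tert-butyldimethylsilyl)oxy]-3-{[(tert-butyldiphenylsilyl)oxy]methyl}-2-oxo-6-(propan-2-yl)cyclohex-3-ene-1-carboxylic acid | CC(C)(C)[Si](C)(C)O[C@H]1C=C(CO[Si](c2ccccc2)(c2ccccc2)C(C)(C)C)C(=O)[C@H](C(=O)O)[C@H]1C(C)C | intermediate
16 | (4R,5S)-4-[(tert-butyldimethylsilyl)oxy]-2-{[(tert-butyldiphenylsilyl)oxy]methyl}-5-(propan-2-yl)cyclohex-2-en-1-one | CC(C)(C)[Si](C)(C)O[C@H]1C=C(CO[Si](c2ccccc2)(c2ccccc2)C(C)(C)C)C(=O)C[C@H]1C(C)C | intermediate
17 | sodium (3R,4R)-4-[(tert-butyldimethylsilyl)oxy]-6-{[(tert-butyldiphenylsilyl)oxy]methyl}-3-(propan-2-yl)cyclohexa-1,5-dien-1-olate | [Na+].CC(C)(C)[Si](C)(C)O[C@H]1C=C(CO[Si](c2ccccc2)(c2ccccc2)C(C)(C)C)C([O-])=C[C@H]1C(C)C | intermediate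
18 | (4S,5R,6R)-4-[(tert-butyldimethylsilyl)oxy]-2-{[(tert-butyldiphenylsilyl)oxy]methyl}-6-hydroxy-5-(propan-2-yl)cyclohex-2-en-1-one | CC(C)(C)[Si](C)(C)O[C@H]1C=C(CO[Si](c2ccccc2)(c2ccccc2)C(C)(C)C)C(=O)[C@H](O)[C@H]1C(C)C | intermediate
19 | (4S,5R,6R)-4-[(tert-butyldimethylsilyl)oxy]-2-{[(tert-butyldiphenylsilyl)oxy]methyl}-6-[(E)-2-methylbut-2-enoyloxy]-5-(propan-2-yl)cyclohex-2-en-1-one | CC(C)(C)[Si](C)(C)O[C@H]1C=C(CO[Si](c2ccccc2)(c2ccccc2)C(C)(C)C)C(=O)[C@H](OC(=O)/C(C)=C/C)[C@H]1C(C)C | intermediate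
20 | (4S,5S,6R)-2-{[(tert-butyldiphenylsilyl)oxy]methyl}-4-hydroxy-6-[(E)-2-methylbut-2-enoyloxy]-5-(propan-2-yl)cyclohex-2-en-1-one | O[C@H]1C=C(CO[Si](c2ccccc2)(c2ccccc2)C(C)(C)C)C(=O)[C@H](OC(=O)/C(C)=C/C)[C@H]1C(C)C | intermediate
21 | (4S,5S,6R)-2-{[(tert-butyldiphenylsilyl)oxy]methyl}-4-[(Z)-2-methylbut-2-enoyloxy]-6-[(E)-2-methylbut-2-enoyloxy]-5-(propan-2-yl)cyclohex-2-en-1-one | C/C=C(/C)C(=O)O[C@H]1C=C(CO[Si](c2ccccc2)(c2ccccc2)C(C)(C)C)C(=O)[C@H](OC(=O)/C(C)=C/C)[C@H]1C(C)C | intermediate
22 | (4S,5S,6R)-2-(hydroxymethyl)-4-[(Z)-2-methylbut-2-enoyloxy]-6-[(E)-2-methylbut-2-enoyloxy]-5-(propan-2-yl)cyclohex-2-en-1-one | C/C=C(/C)C(=O)O[C@H]1C=C(CO)C(=O)[C@H](OC(=O)/C(C)=C/C)[C@H]1C(C)C | target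

**Step count and risks**

Total steps: 13. Longest linear sequence: 12 (steps 1–3 and 5–13; step 4 is the one-step side branch).

Steps most likely to fail:

1. Step 5 (proposed new method). The reaction may stop after the first C–C bond, by silyl transfer to or protonation of the enolate before ring closure. The bridged adduct may fragment back along C6–C1 instead of opening at the oxygen bridge. The chelating beta-keto imide product may hold the copper and stall turnover. Endo or facial selectivity may be poor. Fallback with known chemistry, setting out from 6 and 10: the same Cu(OTf)2/(R,R)-bis(oxazoline) catalyst is run with (CF3)2CHOH as proton source, so that the reaction is stopped on purpose at the vinylogous Mukaiyama–Michael stage and gives 3-[(3S)-3-[(2R)-4-{[(tert-butyldiphenylsilyl)oxy]methyl}-5-oxo-2,5-dihydrofuran-2-yl]-4-methylpentanoyl]oxazolidin-2-one F1. The C6–C1 bond is then closed separately by a titanium-mediated Dieckmann-type condensation (TiCl4, iPr2NEt, CH2Cl2, −78 → −20 °C): soft enolisation of the imide, attack on the lactone carbonyl and expulsion of the C4 oxygen from the tetrahedral intermediate. This returns to the route at 12.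

2. Step 12. Z-to-E isomerisation of the activated angeloyl unit would put a second tiglate on C4. Acylation of the C4 hydroxyl next to the cis isopropyl group may be slow, and the gamma-hydroxy enone may drift under amine base at 75 °C. Fallback, setting out from 20: esterification with 2-[bis(2,2,2-trifluoroethoxy)phosphoryl]propanoic acid (DCC, DMAP cat., CH2Cl2, 0 °C) gives (4S,5S,6R)-4-{2-[bis(2,2,2-trifluoroethoxy)phosphoryl]propanoyloxy}-2-{[(tert-butyldiphenylsilyl)oxy]methyl}-6-[(E)-2-methylbut-2-enoyloxy]-5-(propan-2-yl)cyclohex-2-en-1-one F2, as a mixture of epimers at the phosphonate carbon. A Still–Gennari olefination with acetaldehyde (KN(SiMe3)2, one equivalent, 18-crown-6, THF, −78 °C) then builds the (Z)-alkene in place on the C4 ester. This returns to the route at 21.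

3. Step 7. Alcoholysis at the hindered, enolisable beta-keto imide may be slow, the alcohol may attack the ring carbonyl of the oxazolidinone, or the Lewis acid may strip the C4 silyl ether. Fallback, setting out from 13: hydroperoxide cleavage of the exocyclic imide carbonyl (LiOH, H2O2, THF/H2O, 0 °C, short exposure to limit conjugate epoxidation of the enone; Na2SO3 quench), then acidification to pH 4 and warming to 40 °C so that acid 15 loses CO2. This returns to the route at 16 without passing through 14 and makes no compound outside the list (F0).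

**Further compounds**

F1 | step 5 | 3-[(3S)-3-[(2R)-4-{[(tert-butyldiphenylsilyl)oxy]methyl}-5-oxo-2,5-dihydrofuran-2-yl]-4-methylpentanoyl]oxazolidin-2-one | O=C1O[C@@H](C=C1CO[Si](c2ccccc2)(c2ccccc2)C(C)(C)C)[C@@H](CC(=O)N2CCOC2=O)C(C)C
F2 | step 12 | (4S,5S,6R)-4-{2-[bis(2,2,2-trifluoroethoxy)phosphoryl]propanoyloxy}-2-{[(tert-butyldiphenylsilyl)oxy]methyl}-6-[(E)-2-methylbut-2-enoyloxy]-5-(propan-2-yl)cyclohex-2-en-1-one | CC(C(=O)O[C@H]1C=C(CO[Si](c2ccccc2)(c2ccccc2)C(C)(C)C)C(=O)[C@H](OC(=O)/C(C)=C/C)[C@H]1C(C)C)P(=O)(OCC(F)(F)F)OCC(F)(F)F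
F0 | step 7 | none | none
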